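Ring A of the target is a disguised quinone: O1 on C8a and the methoxy oxygen on C6 are para, C7 carries the second methoxy and C4a the C4 methylene. The route therefore disconnects the C4a–C8a bond and grows ring A in one thermal operation from a four-membered ring. A 4-alkynyl-4-hydroxy-3-methoxycyclobutenone, assembled from methyl semisquarate and an (S)-2-arylpent-4-ynyl silyl ether made by oxazolidinone-controlled propargylation, opens to a ketene that closes onto the alkyne and delivers the 2-methoxy-5-alkylbenzoquinone with every ring A oxygen in place. Reduction then frees the one hydroxyl (future O1) that can close the pyran ring; ring B is unmasked last from a benzyl-protected phenol.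

Key step: step 10

Remark: chroman numbering is used (ring A is the benzo ring, ring B the pendant quinone); C3 of the target is (S) as drawn, and the descriptor stays (S) from compound 11 onward because CH2–O (or C=O) > aryl > CH2–C > H holds throughout; cyclobutenone 18 forms as both epimers at its carbinol carbon, which does not matter because that carbon becomes a quinone carbonyl.

Step 1
Reactants: 1 2-hydroxy-3,4-dimethoxybenzaldehyde
Product: 2 2-(benzyloxy)-3,4-dimethoxybenzaldehyde
Conditions: BnBr, K2CO3, DMF, 60 °C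
Reagents that add atoms: benzyl bromide, BrCc1ccccc1
Why: Williamson etherification of the phenoxide; the benzyl ether keeps this ring B oxygen from competing in the later pyran closure and is removed by hydrogenolysis just before the final oxidation.

Step 2
Reactants: 2 2-(benzyloxy)-3,4-dimethoxybenzaldehyde
Product: 4 [2-(benzyloxy)-3,4-dimethoxyphenyl]acetonitrile, via tosylalkenyl formamide 3 (not isolated)
Conditions: TosMIC, KOtBu (2.2 equiv), DME, −50 °C; then MeOH, reflux
Reagents that add atoms: tosylmethyl isocyanide (TosMIC), Cc1ccc(cc1)S(=O)(=O)C[N+]#[C-]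
Why: Van Leusen reductive cyanation, in which the TosMIC anion adds to the aldehyde, the oxazoline opens to the N-(1-tosylalkenyl)formamide, and methanolysis removes formyl and sulfinate to leave the one-carbon-homologated nitrile.

Step 3
Reactants: 4 [2-(benzyloxy)-3,4-dimethoxyphenyl]acetonitrile
Product: 5 [2-(benzyloxy)-3,4-dimethoxyphenyl]acetic acid
Conditions: KOH, EtOH/H2O, reflux; then aq. HCl
Reagents that add atoms: water, O; potassium hydroxide, [K+].[OH-]
Why: Alkaline nitrile hydrolysis to the carboxylate, under which aryl benzyl and methyl ethers are inert.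

Step 4
Reactants: 5 [2-(benzyloxy)-3,4-dimethoxyphenyl]acetic acid; 6 (4S)-4-benzyl-1,3-oxazolidin-2-one
Product: 8 (4S)-4-benzyl-3-{[2-(benzyloxy)-3,4-dimethoxyphenyl]acetyl}-1,3-oxazolidin-2-one, via mixed pivalic anhydride 7 (not isolated)
Conditions: PivCl, Et3N, THF, −20 °C; then 6, LiCl, rt
Reagents that add atoms: pivaloyl chloride, CC(C)(C)C(Cl)=O (its acyl group is present in 7 only)
Why: N-acylation of the oxazolidinone through the mixed pivalic anhydride, the LiCl/Et3N-activated auxiliary attacking the less hindered arylacetyl carbonyl.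

Step 5
Reactants: 8 (4S)-4-benzyl-3-{[2-(benzyloxy)-3,4-dimethoxyphenyl]acetyl}-1,3-oxazolidin-2-one; 9 propargyl bromide (3-bromoprop-1-yne)
Product: 11 (4S)-4-benzyl-3-{(2S)-2-[2-(benzyloxy)-3,4-dimethoxyphenyl]pent-4-ynoyl}-1,3-oxazolidin-2-one, via sodium enolate 10 (not isolated)
Conditions: NaN(SiMe3)2, THF, −78 °C; then 9 (3 equiv), −78 → −45 °C; AcOH quench at −78 °C
Reagents that add atoms: sodium bis(trimethylsilyl)amide, [Na+].C[Si](C)(C)[N-][Si](C)(C)C (its sodium is present in 10 only)
Why: Evans asymmetric alkylation, in which the chelated (Z)-sodium enolate is attacked by propargyl bromide on the face opposite the C4 benzyl group of the (S)-auxiliary, so that the new stereocentre is set as (S) (aryl outranks the propargylic carbon).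

Step 6
Reactants: 11 (4S)-4-benzyl-3-{(2S)-2-[2-(benzyloxy)-3,4-dimethoxyphenyl]pent-4-ynoyl}-1,3-oxazolidin-2-one
Product: 12 (2S)-2-[2-(benzyloxy)-3,4-dimethoxyphenyl]pent-4-yn-1-ol
Conditions: LiBH4, H2O (1 equiv), Et2O, 0 °C
Reagents that add atoms: none
Why: Reductive cleavage of the imide with LiBH4 should give the primary alcohol without enolising the benzylic stereocentre and return the auxiliary.

Step 7
Reactants: 12 (2S)-2-[2-(benzyloxy)-3,4-dimethoxyphenyl]pent-4-yn-1-ol
Product: 13 {[(2S)-2-[2-(benzyloxy)-3,4-dimethoxyphenyl]pent-4-yn-1-yl]oxy}(tert-butyl)dimethylsilane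
Conditions: TBSCl, imidazole, DMF, rt
Reagents that add atoms: tert-butyldimethylsilyl chloride, CC(C)(C)[Si](C)(C)Cl
Why: Standard silylation of a primary alcohol; the silyl ether keeps the hydroxyl away from the acetylide, the semisquarate and the ketene of the next steps, and the carbon is activated only once, later, when the internal phenol is present.

Step 8
Reactants: 14 dimethyl squarate (3,4-dimethoxycyclobut-3-ene-1,2-dione)
Product: 16 3-methoxycyclobut-3-ene-1,2-dione, via hydroxy dimethoxycyclobutenone 15 (not isolated)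
Conditions: LiAlH(OtBu)3, THF, −78 → −20 °C; then conc. HCl (cat.), CH2Cl2, rt; used promptly
Reagents that add atoms: none
Why: Mono-reduction of one squarate carbonyl by the hindered hydride, then acid-catalysed loss of methanol from the resulting hydroxy enol ether, is the established way from a squarate diester to a semisquarate ester.

Step 9
Reactants: 13 {[(2S)-2-[2-(benzyloxy)-3,4-dimethoxyphenyl]pent-4-yn-1-yl]oxy}(tert-butyl)dimethylsilane; 16 3-methoxycyclobut-3-ene-1,2-dione
Product: 18 4-{(4S)-4-[2-(benzyloxy)-3,4-dimethoxyphenyl]-5-[(tert-butyldimethylsilyl)oxy]pent-1-yn-1-yl}-4-hydroxy-3-methoxycyclobut-2-en-1-one (both epimers at the carbinol carbon), via lithium acetylide 17 (not isolated)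
Conditions: n-BuLi (1.0 equiv), THF, −78 °C; then added to 16 (1.3 equiv), THF, −78 °C; aq. NH4Cl at −78 °C; Et3N-deactivated silica
Reagents that add atoms: n-butyllithium, [Li]CCCC (its lithium is present in 17 only)
Why: 1,2-Addition of a lithium acetylide to a cyclobutenedione, which should occur at the ketone-like carbonyl next to the methoxy-bearing carbon because the other carbonyl is a deactivated vinylogous ester; the new carbinol centre is uncontrolled and is erased in step 10.

Step 10
Reactants: 18 4-{(4S)-4-[2-(benzyloxy)-3,4-dimethoxyphenyl]-5-[(tert-butyldimethylsilyl)oxy]pent-1-yn-1-yl}-4-hydroxy-3-methoxycyclobut-2-en-1-one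
Product: 20 2-{(2S)-2-[2-(benzyloxy)-3,4-dimethoxyphenyl]-3-[(tert-butyldimethylsilyl)oxy]propyl}-5-methoxycyclohexa-2,5-diene-1,4-dione, via enynyl ketene 19 (not isolated)
Conditions: toluene (degassed, 0.01 M), 110 °C
Reagents that add atoms: none
Why: Heating should trigger conrotatory 4π electrocyclic opening of the C1–C4 bond of the cyclobutenone, the hydroxyl rotating outward so that the alkyne lies cis to the ketene in 19. The ketene carbon (future C8a) then bonds to the distal, chain-bearing alkyne carbon (future C4a) in a 6-endo-dig closure that gives an aryl-type diradical, and transfer of the hydroxyl hydrogen to the radical at future C5 releases the quinone. This is the known thermal ring expansion of 4-alkynyl-4-hydroxycyclobutenones to 1,4-benzoquinones (Moore rearrangement), established for squarate- and semisquarate-derived substrates. No stereocentre is formed: the carbinol centre is destroyed, so both epimers of 18 converge, and the (S) centre of the chain is two bonds from the nearest reacting carbon and is not touched. The step needs six- over five-membered closure, which the alkyl (not radical-stabilising) substituent on the alkyne favours, and the ring A pattern follows from connectivity, the chain ending beside the ketene-derived carbonyl and the methoxy group beside the carbinol-derived one.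

Step 11
Reactants: 20 2-{(2S)-2-[2-(benzyloxy)-3,4-dimethoxyphenyl]-3-[(tert-butyldimethylsilyl)oxy]propyl}-5-methoxycyclohexa-2,5-diene-1,4-dione
Product: 22 2-{(2S)-2-[2-(benzyloxy)-3,4-dimethoxyphenyl]-3-hydroxypropyl}-5-methoxybenzene-1,4-diol, via hydroquinone silyl ether 21 (not isolated)
Conditions: Na2S2O4, EtOAc/H2O, rt; then HCl (1% in MeOH), 0 °C → rt, under argon
Reagents that add atoms: none
Why: Dithionite reduction of the quinone to the hydroquinone, then acid methanolysis of the primary silyl ether, so that the oxidation-prone hydroquinone meets only acid and never base in air.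

Step 12
Reactants: 22 2-{(2S)-2-[2-(benzyloxy)-3,4-dimethoxyphenyl]-3-hydroxypropyl}-5-methoxybenzene-1,4-diol
Product: 23 (3S)-3-[2-(benzyloxy)-3,4-dimethoxyphenyl]-7-methoxy-3,4-dihydro-2H-chromen-6-ol
Conditions: PPh3, DIAD (premixed at 0 °C), THF (degassed, 0.01 M), slow addition of 22, 0 °C → rt
Reagents that add atoms: none
Why: Intramolecular Mitsunobu etherification (6-exo-tet displacement at the primary carbon), in which only the hydroxyl ortho to the chain (future O1) can reach, the para hydroxyl and the benzyl-masked ring B oxygen cannot compete, and C3 keeps its configuration because the displaced carbon is not the stereocentre.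

Step 13
Reactants: 23 (3S)-3-[2-(benzyloxy)-3,4-dimethoxyphenyl]-7-methoxy-3,4-dihydro-2H-chromen-6-ol
Product: 24 (3S)-3-[2-(benzyloxy)-3,4-dimethoxyphenyl]-6,7-dimethoxy-3,4-dihydro-2H-chromene
Conditions: MeI, K2CO3, acetone, 50 °C, under argon
Reagents that add atoms: iodomethane, CI
Why: Williamson methylation of the single remaining phenol completes the 6,7-dimethoxy pattern of ring A.

Step 14
Reactants: 24 (3S)-3-[2-(benzyloxy)-3,4-dimethoxyphenyl]-6,7-dimethoxy-3,4-dihydro-2H-chromene
Product: 25 6-[(3S)-6,7-dimethoxy-3,4-dihydro-2H-chromen-3-yl]-2,3-dimethoxyphenol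
Conditions: H2 (1 atm), 10% Pd/C, EtOAc/EtOH, rt
Reagents that add atoms: none
Why: Hydrogenolysis of the aryl benzyl ether, to which the aryl methyl ethers and the chroman are inert.

Step 15
Reactants: 25 6-[(3S)-6,7-dimethoxy-3,4-dihydro-2H-chromen-3-yl]-2,3-dimethoxyphenol
Product: 26 2-[(3S)-6,7-dimethoxy-3,4-dihydro-2H-chromen-3-yl]-5,6-dimethoxycyclohexa-2,5-diene-1,4-dione
Conditions: (KSO3)2NO (2.5 equiv), KH2PO4 buffer, H2O/acetone, rt
Reagents that add atoms: potassium nitrosodisulfonate, [K+].[K+].[O]N(S(=O)(=O)[O-])S(=O)(=O)[O-]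
Why: Teuber oxidation, in which the nitrosodisulfonate radical converts the phenol with a free para position into the p-quinone, leaves the fully etherified ring A alone, and works in neutral buffer so that the C3–H next to the new quinone is not enolised.

Compound list

1 | 2-hydroxy-3,4-dimethoxybenzaldehyde | COc1ccc(C=O)c(O)c1OC | starting material
2 | 2-(benzyloxy)-3,4-dimethoxybenzaldehyde | COc1ccc(C=O)c(OCc2ccccc2)c1OC | intermediate
3 | N-{2-[2-(benzyloxy)-3,4-dimethoxyphenyl]-1-(4-methylbenzenesulfonyl)ethenyl}formamide (alkene geometry not defined; potassium salt in the flask) | O=CNC(=Cc1ccc(OC)c(OC)c1OCc1ccccc1)S(=O)(=O)c1ccc(C)cc1 | intermediate (not isolated)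
4 | [2-(benzyloxy)-3,4-dimethoxyphenyl]acetonitrile | N#CCc1ccc(OC)c(OC)c1OCc1ccccc1 | intermediate
5 | [2-(benzyloxy)-3,4-dimethoxyphenyl]acetic acid | OC(=O)Cc1ccc(OC)c(OC)c1OCc1ccccc1 | intermediate
6 | (4S)-4-benzyl-1,3-oxazolidin-2-one | O=C1N[C@@H](Cc2ccccc2)CO1 | starting material
7 | [2-(benzyloxy)-3,4-dimethoxyphenyl]acetic pivalic anhydride | CC(C)(C)C(=O)OC(=O)Cc1ccc(OC)c(OC)c1OCc1ccccc1 | intermediate (not isolated)
8 | (4S)-4-benzyl-3-{[2-(benzyloxy)-3,4-dimethoxyphenyl]acetyl}-1,3-oxazolidin-2-one | O=C(Cc1ccc(OC)c(OC)c1OCc1ccccc1)N1[C@@H](Cc2ccccc2)COC1=O | intermediate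
9 | propargyl bromide (3-bromoprop-1-yne) | C#CCBr | starting material
10 | sodium (Z)-enolate of 8 | [Na+].[O-]/C(=C\c1ccc(OC)c(OC)c1OCc1ccccc1)N1[C@@H](Cc2ccccc2)COC1=O | intermediate (not isolated)
11 | (4S)-4-benzyl-3-{(2S)-2-[2-(benzyloxy)-3,4-dimethoxyphenyl]pent-4-ynoyl}-1,3-oxazolidin-2-one | C#CC[C@H](C(=O)N1[C@@H](Cc2ccccc2)COC1=O)c1ccc(OC)c(OC)c1OCc1ccccc1 | intermediate
12 | (2S)-2-[2-(benzyloxy)-3,4-dimethoxyphenyl]pent-4-yn-1-ol | C#CC[C@H](CO)c1ccc(OC)c(OC)c1OCc1ccccc1 | intermediate
13 | {[(2S)-2-[2-(benzyloxy)-3,4-dimethoxyphenyl]pent-4-yn-1-yl]oxy}(tert-butyl)dimethylsilane | C#CC[C@H](CO[Si](C)(C)C(C)(C)C)c1ccc(OC)c(OC)c1OCc1ccccc1 | intermediate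
14 | dimethyl squarate (3,4-dimethoxycyclobut-3-ene-1,2-dione) | COC1=C(OC)C(=O)C1=O | starting material
15 | 4-hydroxy-2,3-dimethoxycyclobut-2-en-1-one (racemic) | COC1=C(OC)C(=O)C1O | intermediate (not isolated)
16 | 3-methoxycyclobut-3-ene-1,2-dione (methyl semisquarate) | COC1=CC(=O)C1=O | intermediate
17 | lithium acetylide of 13 | [Li]C#CC[C@H](CO[Si](C)(C)C(C)(C)C)c1ccc(OC)c(OC)c1OCc1ccccc1 | intermediate (not isolated)
18 | 4-{(4S)-4-[2-(benzyloxy)-3,4-dimethoxyphenyl]-5-[(tert-butyldimethylsilyl)oxy]pent-1-yn-1-yl}-4-hydroxy-3-methoxycyclobut-2-en-1-one (both epimers at the carbinol carbon) | O=C1C=C(OC)C1(O)C#CC[C@H](CO[Si](C)(C)C(C)(C)C)c1ccc(OC)c(OC)c1OCc1ccccc1 | intermediate (precursor of the key step)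
19 | (3Z,8S)-8-[2-(benzyloxy)-3,4-dimethoxyphenyl]-9-[(tert-butyldimethylsilyl)oxy]-4-hydroxy-3-methoxynona-1,3-dien-5-yn-1-one (alkyne cis to the ketene) | O=C=C/C(OC)=C(/O)C#CC[C@H](CO[Si](C)(C)C(C)(C)C)c1ccc(OC)c(OC)c1OCc1ccccc1 | intermediate (not isolated)
20 | 2-{(2S)-2-[2-(benzyloxy)-3,4-dimethoxyphenyl]-3-[(tert-butyldimethylsilyl)oxy]propyl}-5-methoxycyclohexa-2,5-diene-1,4-dione | COC1=CC(=O)C(C[C@H](CO[Si](C)(C)C(C)(C)C)c2ccc(OC)c(OC)c2OCc2ccccc2)=CC1=O | intermediate (product of the key step)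
21 | 2-{(2S)-2-[2-(benzyloxy)-3,4-dimethoxyphenyl]-3-[(tert-butyldimethylsilyl)oxy]propyl}-5-methoxybenzene-1,4-diol | COc1cc(O)c(C[C@H](CO[Si](C)(C)C(C)(C)C)c2ccc(OC)c(OC)c2OCc2ccccc2)cc1O | intermediate (not isolated)
22 | 2-{(2S)-2-[2-(benzyloxy)-3,4-dimethoxyphenyl]-3-hydroxypropyl}-5-methoxybenzene-1,4-diol | COc1cc(O)c(C[C@H](CO)c2ccc(OC)c(OC)c2OCc2ccccc2)cc1O | intermediate
23 | (3S)-3-[2-(benzyloxy)-3,4-dimethoxyphenyl]-7-methoxy-3,4-dihydro-2H-chromen-6-ol | COc1ccc([C@H]2COc3cc(OC)c(O)cc3C2)c(OCc2ccccc2)c1OC | intermediate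
24 | (3S)-3-[2-(benzyloxy)-3,4-dimethoxyphenyl]-6,7-dimethoxy-3,4-dihydro-2H-chromene | COc1ccc([C@H]2COc3cc(OC)c(OC)cc3C2)c(OCc2ccccc2)c1OC | intermediate
25 | 6-[(3S)-6,7-dimethoxy-3,4-dihydro-2H-chromen-3-yl]-2,3-dimethoxyphenol | COc1ccc([C@H]2COc3cc(OC)c(OC)cc3C2)c(O)c1OC | intermediate
26 | 2-[(3S)-6,7-dimethoxy-3,4-dihydro-2H-chromen-3-yl]-5,6-dimethoxycyclohexa-2,5-diene-1,4-dione | COC1=C(OC)C(=O)C([C@H]2COc3cc(OC)c(OC)cc3C2)=CC1=O | target

Total step count: 15.
Longest linear sequence: 14 steps (steps 1–7 and 9–15 from 1; step 8 is a one-step side branch from 14).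

Steps most likely to fail

1. Step 10 (key step). The ketene may close onto the proximal alkyne carbon to give a five-membered alkylidenecyclopentenedione, or the diradical may abstract hydrogen from the benzyl or silyl groups before the hydroxyl hydrogen is delivered. The fallback keeps the same ring construction but makes it closed-shell; it sets out from 13 and comes back at 21. Hydrozirconation of 13 with Cp2Zr(H)Cl in THF and iodinolysis with I2 should give the vinyl iodide {[(2S,4E)-2-[2-(benzyloxy)-3,4-dimethoxyphenyl]-5-iodopent-4-en-1-yl]oxy}(tert-butyl)dimethylsilane F1. Iodine–lithium exchange (t-BuLi, 2 equiv, Et2O, −78 °C) gives [(1E,4S)-4-[2-(benzyloxy)-3,4-dimethoxyphenyl]-5-[(tert-butyldimethylsilyl)oxy]pent-1-en-1-yl]lithium F2. Addition of F2 to 16 at −78 °C gives 4-{(1E,4S)-4-[2-(benzyloxy)-3,4-dimethoxyphenyl]-5-[(tert-butyldimethylsilyl)oxy]pent-1-en-1-yl}-4-hydroxy-3-methoxycyclobut-2-en-1-one F3. Heating F3 in toluene at 110 °C should open it to the dienylketene (3Z,5E,8S)-8-[2-(benzyloxy)-3,4-dimethoxyphenyl]-9-[(tert-butyldimethylsilyl)oxy]-4-hydroxy-3-methoxynona-1,3,5-trien-1-one F4, whose 6π electrocyclisation and enolisation deliver hydroquinone 21 directly, ready for the acid methanolysis of step 11.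

2. Step 9. The acetylide may attack the vinylogous-ester carbonyl or add in conjugate fashion at the methoxy-bearing carbon, the semisquarate may decompose under the basic conditions, or the adduct may lose methanol on work-up. The fallback gives up the four-membered ring and brings ring A in as a preformed arene; it sets out from 8 and comes back at 24. The sodium enolate 10 is alkylated with commercial 2-bromo-4,5-dimethoxybenzyl bromide (COc1cc(Br)c(CBr)cc1OC), with the same facial control as in step 5, to give (4S)-4-benzyl-3-{(2S)-2-[2-(benzyloxy)-3,4-dimethoxyphenyl]-3-(2-bromo-4,5-dimethoxyphenyl)propanoyl}-1,3-oxazolidin-2-one F5. LiBH4 reduction gives (2S)-2-[2-(benzyloxy)-3,4-dimethoxyphenyl]-3-(2-bromo-4,5-dimethoxyphenyl)propan-1-ol F6. Intramolecular aryl C–O coupling of the primary alcohol with the aryl bromide (Pd(OAc)2, 2-(di-tert-butylphosphino)-1,1'-binaphthyl, Cs2CO3, toluene, 80 °C) should close the pyran ring to 24.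

3. Step 12. The azodicarboxylate may oxidise the electron-rich hydroquinone before the phosphonium betaine engages the alcohol, or the para hydroxyl may be etherified intermolecularly. The fallback installs the leaving group while both phenols are still masked as the quinone and closes the ring by phenoxide displacement; it sets out from 20 and comes back at 23. HF·pyridine in THF removes the silyl group to give 2-{(2S)-2-[2-(benzyloxy)-3,4-dimethoxyphenyl]-3-hydroxypropyl}-5-methoxycyclohexa-2,5-diene-1,4-dione F7. MsCl and Et3N in CH2Cl2 at −20 °C give (2S)-2-[2-(benzyloxy)-3,4-dimethoxyphenyl]-3-(4-methoxy-3,6-dioxocyclohexa-1,4-dien-1-yl)propyl methanesulfonate F8. Reduction with Na2S2O4 gives (2S)-2-[2-(benzyloxy)-3,4-dimethoxyphenyl]-3-(2,5-dihydroxy-4-methoxyphenyl)propyl methanesulfonate F9, which with K2CO3 in degassed acetone should cyclise by intramolecular Williamson etherification to 23.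

Further compounds

F1 | step 10 | {[(2S,4E)-2-[2-(benzyloxy)-3,4-dimethoxyphenyl]-5-iodopent-4-en-1-yl]oxy}(tert-butyl)dimethylsilane | I/C=C/C[C@H](CO[Si](C)(C)C(C)(C)C)c1ccc(OC)c(OC)c1OCc1ccccc1
F2 | step 10 | [(1E,4S)-4-[2-(benzyloxy)-3,4-dimethoxyphenyl]-5-[(tert-butyldimethylsilyl)oxy]pent-1-en-1-yl]lithium | [Li]/C=C/C[C@H](CO[Si](C)(C)C(C)(C)C)c1ccc(OC)c(OC)c1OCc1ccccc1
F3 | step 10 | 4-{(1E,4S)-4-[2-(benzyloxy)-3,4-dimethoxyphenyl]-5-[(tert-butyldimethylsilyl)oxy]pent-1-en-1-yl}-4-hydroxy-3-methoxycyclobut-2-en-1-one | O=C1C=C(OC)C1(O)/C=C/C[C@H](CO[Si](C)(C)C(C)(C)C)c1ccc(OC)c(OC)c1OCc1ccccc1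
F4 | step 10 | (3Z,5E,8S)-8-[2-(benzyloxy)-3,4-dimethoxyphenyl]-9-[(tert-butyldimethylsilyl)oxy]-4-hydroxy-3-methoxynona-1,3,5-trien-1-one | O=C=C/C(OC)=C(/O)\C=C\C[C@H](CO[Si](C)(C)C(C)(C)C)c1ccc(OC)c(OC)c1OCc1ccccc1
F5 | step 9 | (4S)-4-benzyl-3-{(2S)-2-[2-(benzyloxy)-3,4-dimethoxyphenyl]-3-(2-bromo-4,5-dimethoxyphenyl)propanoyl}-1,3-oxazolidin-2-one | COc1cc(Br)c(C[C@H](C(=O)N2[C@@H](Cc3ccccc3)COC2=O)c2ccc(OC)c(OC)c2OCc2ccccc2)cc1OC
F6 | step 9 | (2S)-2-[2-(benzyloxy)-3,4-dimethoxyphenyl]-3-(2-bromo-4,5-dimethoxyphenyl)propan-1-ol | COc1cc(Br)c(C[C@H](CO)c2ccc(OC)c(OC)c2OCc2ccccc2)cc1OC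
F7 | step 12 | 2-{(2S)-2-[2-(benzyloxy)-3,4-dimethoxyphenyl]-3-hydroxypropyl}-5-methoxycyclohexa-2,5-diene-1,4-dione | COC1=CC(=O)C(C[C@H](CO)c2ccc(OC)c(OC)c2OCc2ccccc2)=CC1=O
F8 | step 12 | (2S)-2-[2-(benzyloxy)-3,4-dimethoxyphenyl]-3-(4-methoxy-3,6-dioxocyclohexa-1,4-dien-1-yl)propyl methanesulfonate | COC1=CC(=O)C(C[C@H](COS(C)(=O)=O)c2ccc(OC)c(OC)c2OCc2ccccc2)=CC1=O
F9 | step 12 | (2S)-2-[2-(benzyloxy)-3,4-dimethoxyphenyl]-3-(2,5-dihydroxy-4-methoxyphenyl)propyl methanesulfonate | COc1cc(O)c(C[C@H](COS(C)(=O)=O)c2ccc(OC)c(OC)c2OCc2ccccc2)cc1O
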